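**Retrosynthetic overview**

1. Last bond, C4–C5: an intramolecular Nozaki–Hiyama–Kishi addition of a C4 alkenyl triflate to a C5 aldehyde closes the ten-membered carbocycle (C1–C10) of acyclic 26 and creates the C5 carbinol and the C4=C15 methylene at once, giving the target with no protecting groups left.
2. Enabling feature: the 2-methylene-1-ol unit C15H2=C4–C5H(OH) inside the ten-membered ring, with C5 next to the lactone-bearing C6 (an α-acyloxy aldehyde in the precursor), and three rigid turn elements in the chain (cis-2,3-oxirane, trans-1,10-oxirane, trans-fused γ-lactone ring).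
3. The triflate comes from a cis-α,β-epoxy methyl ketone; both oxiranes are set on an acyclic (1(10)E,2Z)-dienol by Shi epoxidation (C10/C1) and then carbinol-directed peracid epoxidation (C2/C3).
4. C1–C2 by Stille coupling (E-alkenyl iodide from alkyne carboalumination plus an (R,Z)-stannyl butenol); C8–C9 by asymmetric propargylation; C7–C8 by trans-selective vinyl cuprate addition to (S)-5-(silyloxymethyl)butenolide (C6 from the chiral pool).
5. Ring order: γ-lactone (purchased) → 1,10-oxirane → 2,3-oxirane → ten-membered carbocycle.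

Key step: step 18

Remark on the chemistry: the target is read as (1R,2S,3S,5S,6S,7R,8S,10R)-1,10:2,3-diepoxy-5-hydroxy-8-angeloyloxygermacra-4(15),11(13)-dien-12,6-olide (trans-fused lactone, trans-1,10-oxirane, cis-2,3-oxirane, Z ester); these locants (C1–C15, C12 = lactone carbonyl) are used for all intermediates, and the SMILES strings are authoritative for configuration.

**Route**

Step 1
Reactants: 1 (S)-5-(hydroxymethyl)furan-2(5H)-one
Product: 2 (S)-5-{[(tert-butyldiphenylsilyl)oxy]methyl}furan-2(5H)-one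
Conditions: TBDPSCl, imidazole, DMF, 0 °C to rt
Reagents that add atoms: tert-butyl(chloro)diphenylsilane, CC(C)(C)[Si](Cl)(c1ccccc1)c1ccccc1
Why: Imidazole-promoted silylation of the primary alcohol; the C6 stereocentre is not touched.

Step 2
Reactants: 2 (S)-5-{[(tert-butyldiphenylsilyl)oxy]methyl}furan-2(5H)-one
Product: 3 (4R,5S)-5-{[(tert-butyldiphenylsilyl)oxy]methyl}-4-vinyldihydrofuran-2(3H)-one (trans)
Conditions: CH2=CHMgBr, CuBr·SMe2 (10 mol%), THF, −78 to −40 °C; aq. NH4Cl
Reagents that add atoms: vinylmagnesium bromide, C=C[Mg]Br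
Why: Copper-catalysed conjugate addition to the butenolide; the C6 silyloxymethyl group blocks its own face, so vinyl should enter anti to it and set C7 trans to C6.

Step 3
Reactants: 3 (4R,5S)-5-{[(tert-butyldiphenylsilyl)oxy]methyl}-4-vinyldihydrofuran-2(3H)-one
Product: 5 (2S,3S)-2-{[(tert-butyldiphenylsilyl)oxy]methyl}-5-oxotetrahydrofuran-3-carbaldehyde (C8 aldehyde), via secondary ozonide 4 (not isolated)
Conditions: O3, CH2Cl2, −78 °C; PPh3, −78 °C to rt; used at once
Reagents that add atoms: ozone, [O-][O+]=O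
Why: Ozonolysis with reductive work-up cleaves the only C=C bond; the neutral conditions should avoid epimerisation at C7 and β-elimination of the lactone oxygen.

Step 4
Reactants: 5 (2S,3S)-2-{[(tert-butyldiphenylsilyl)oxy]methyl}-5-oxotetrahydrofuran-3-carbaldehyde
Product: 6 (4R,5S)-5-{[(tert-butyldiphenylsilyl)oxy]methyl}-4-[(1S)-1-hydroxybut-3-yn-1-yl]dihydrofuran-2(3H)-one
Conditions: allenylboronic acid pinacol ester, (S)-TRIP phosphoric acid (10 mol%), 4 Å molecular sieves, toluene, −20 °C; aqueous work-up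
Reagents that add atoms: allenylboronic acid pinacol ester, C=C=CB1OC(C)(C)C(C)(C)O1
Why: Chiral phosphoric acid-catalysed propargylation through a closed six-membered transition state; the (S)-catalyst is the antipode expected to direct Si-face attack at C8, which is also the Felkin–Anh face (C6 branch anti), so reagent and substrate control should be matched for 8S.

Step 5
Reactants: 6 (4R,5S)-5-{[(tert-butyldiphenylsilyl)oxy]methyl}-4-[(1S)-1-hydroxybut-3-yn-1-yl]dihydrofuran-2(3H)-one
Product: 7 triethylsilyl ether of 6 [(1S)-1-(triethylsilyloxy)but-3-yn-1-yl side chain at C7]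
Conditions: Et3SiOTf, 2,6-lutidine, CH2Cl2, −78 °C
Reagents that add atoms: triethylsilyl trifluoromethanesulfonate, CC[Si](CC)(CC)OS(=O)(=O)C(F)(F)F
Why: Silylation of the secondary alcohol under non-equilibrating conditions, which also blocks translactonisation to the 12,8-lactone.

Step 6
Reactants: 7 triethylsilyl ether of 6
Product: 9 E-alkenyl iodide carrying the (1S,3E)-4-iodo-3-methyl-1-(triethylsilyloxy)but-3-en-1-yl chain at C7, via E-alkenyldimethylalane 8 (not isolated)
Conditions: AlMe3, Cp2ZrCl2 (20 mol%), H2O (1 equiv), CH2Cl2, −20 °C; then iodine, THF, −20 to 0 °C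
Reagents that add atoms: trimethylaluminium, C[Al](C)C; iodine, [I][I]
Why: Negishi zirconium-catalysed syn-carboalumination puts methyl on C10 and aluminium on the terminal C1, and iodinolysis with retention should give the E-iodide (C9 trans to iodine); the short low-temperature reaction spares the lactone.

Step 7
Reactants: 9 E-alkenyl iodide (saturated lactone, C8 triethylsilyl ether)
Product: 12 α-methylene lactone (C11=C13) with C8 triethylsilyl ether and E-alkenyl iodide, via Mannich base 10 (not isolated), via methiodide 11 (not isolated)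
Conditions: LiN(iPr)2, THF, −78 °C, then CH2=NMe2 iodide; MeI, THF, rt; aq. NaHCO3, CH2Cl2
Reagents that add atoms: N,N-dimethylmethyleneiminium iodide (Eschenmoser's salt), C=[N+](C)C.[I-]; iodomethane, C[I] (its methyl group is carried only in 11 and leaves as trimethylamine)
Why: Lactone enolate Mannich reaction followed by quaternisation and elimination of trimethylamine, the standard α-methylenation of γ-lactones; C7 is not enolisable, so no stereocentre is at risk.

Step 8
Reactants: 12 α-methylene lactone with C8 triethylsilyl ether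
Product: 13 C8 alcohol [(1S,3E)-1-hydroxy-4-iodo-3-methylbut-3-en-1-yl chain at C7]
Conditions: HF·pyridine, pyridine, THF, 0 °C
Reagents that add atoms: none
Why: Buffered fluoride should cleave the secondary triethylsilyl ether much faster than the primary tert-butyldiphenylsilyl ether.

Step 9
Reactants: 13 C8 alcohol; 14 angelic acid [(Z)-2-methylbut-2-enoic acid]
Product: 16 C8 angelate carrying the E-alkenyl iodide, via angelic 2,4,6-trichlorobenzoic anhydride 15 (not isolated)
Conditions: 14, 2,4,6-trichlorobenzoyl chloride, Et3N, toluene, rt; then 13, toluene, 80 °C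
Reagents that add atoms: 2,4,6-trichlorobenzoyl chloride, O=C(Cl)c1c(Cl)cc(Cl)cc1Cl (its acyl group is carried only in 15)
Why: Yamaguchi-type mixed-anhydride esterification run without a nucleophilic amine catalyst, the variant that keeps the Z (angelate) geometry; C8 reacts with retention.

Step 10
Reactants: 17 (R)-but-3-yn-2-ol
Product: 19 (R,Z)-4-(tributylstannyl)but-3-en-2-ol, via cyclic alkenylalanate 18 (not isolated)
Conditions: LiAlH4, THF, 0 °C to rt; Bu3SnOTf, −78 °C to rt
Reagents that add atoms: LiAlH4, [Li+].[AlH4-] (lithium and aluminium are carried only in 18); tributyltin trifluoromethanesulfonate, CCCC[Sn](CCCC)(CCCC)OS(=O)(=O)C(F)(F)F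
Why: Hydroxyl-directed trans-hydroalumination of the propargylic alcohol (hydride to C3, aluminium to C4 in a five-membered alanate) and Al-to-Sn exchange with retention should give the Z-stannane; the carbinol centre is untouched.

Step 11
Reactants: 16 C8 angelate with E-alkenyl iodide; 19 (R,Z)-4-(tributylstannyl)but-3-en-2-ol
Product: 20 (1(10)E,2Z)-dienol with (4R)-carbinol
Conditions: Pd2(dba)3 (5 mol%), AsPh3, CuI, DMF, rt
Reagents that add atoms: none
Why: Stille coupling (zerovalent palladium, copper co-catalysis) proceeds with retention at both alkenyl carbons and forms C1–C2 with the E,Z-diene geometry under neutral conditions that spare the two enoates.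

Step 12
Reactants: 20 (1(10)E,2Z)-dienol
Product: 21 (10R,1R)-trans-1,10-oxirane (vinyl oxirane with Z-allylic 4R alcohol)
Conditions: Shi ketone (D-fructose-derived, 30 mol%), KHSO5 (Oxone), K2CO3, Bu4NHSO4, MeCN–dimethoxymethane–aq. Na2B4O7 buffer, pH about 10, 0 °C
Reagents that add atoms: potassium peroxymonosulfate, [K+].[O-]S(=O)(=O)OO
Why: Shi asymmetric epoxidation through a spiro transition state; the chiral dioxirane should take the E-trisubstituted C10=C1 bond (the Z bond is a poor substrate and is deactivated by the allylic OH), and the D-fructose catalyst gives the face that leads to (R,R)-epoxides from trans-type olefins, i.e. 10R,1R.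

Step 13
Reactants: 21 (10R,1R)-trans-1,10-oxirane with Z-allylic alcohol
Product: 22 bis-oxirane carbinol (additional cis-2,3-oxirane, 2S,3S, threo to the 4R carbinol)
Conditions: mCPBA, Na2HPO4, CH2Cl2, 0 °C
Reagents that add atoms: 3-chloroperoxybenzoic acid, OOC(=O)c1cccc(Cl)c1
Why: Hydroxyl-directed peracid epoxidation of a Z-allylic alcohol; A(1,3) strain holds the carbinol hydrogen in the alkene plane, so the (4R)-hydroxyl should deliver oxygen to one face (threo) and set 2S,3S, the cis-oxirane following from the Z geometry, while the electron-poor enoates do not react.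

Step 14
Reactants: 22 bis-oxirane carbinol
Product: 23 cis-α,β-epoxy methyl ketone (C4 ketone)
Conditions: Dess–Martin periodinane, NaHCO3, CH2Cl2, 0 °C to rt
Reagents that add atoms: none
Why: Buffered Dess–Martin oxidation of the secondary alcohol; the oxirane C3–H is not enolisable under these conditions, so the cis-oxirane should be kept.

Step 15
Reactants: 23 cis-α,β-epoxy methyl ketone
Product: 24 C4 enol triflate (C4 bears OTf and the C15 methylene)
Conditions: KN(SiMe3)2, THF, −78 °C; Comins' reagent, −78 °C; aq. NH4Cl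
Reagents that add atoms: N-(5-chloropyridin-2-yl)-1,1,1-trifluoro-N-(trifluoromethylsulfonyl)methanesulfonamide (Comins' reagent), FC(F)(F)S(=O)(=O)N(c1ccc(Cl)cn1)S(=O)(=O)C(F)(F)F
Why: Kinetic deprotonation of the methyl ketone (its only enolisable side and the most acidic C–H in the molecule) and O-triflation of the enolate, the standard route to 1,1-disubstituted alkenyl triflates.

Step 16
Reactants: 24 C4 enol triflate with C5 silyl ether
Product: 25 primary C5 alcohol
Conditions: HF·pyridine, pyridine, THF, 0 °C to rt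
Reagents that add atoms: none
Why: Buffered HF·pyridine removes the primary silyl ether; enol triflate, oxiranes and esters should tolerate it (basic fluoride is avoided because it can eliminate the triflate).

Step 17
Reactants: 25 primary C5 alcohol
Product: 26 seco-aldehyde (C5 aldehyde on the lactone carbon C6)
Conditions: Dess–Martin periodinane, NaHCO3, CH2Cl2, 0 °C; used crude
Reagents that add atoms: none
Why: Buffered Dess–Martin oxidation gives the α-acyloxy aldehyde without base, which should avoid epimerisation at C6.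

Step 18
Reactants: 26 seco-aldehyde
Product: 28 target (1R,2S,3S,5S,6S,7R,8S,10R)-1,10:2,3-diepoxy-5-hydroxy-8-angeloyloxygermacra-4(15),11(13)-dien-12,6-olide, via alkenylchromium dichloride 27 (not isolated)
Conditions: CrCl2 (10 equiv), NiCl2 (0.1 equiv), DMF–THF, rt, syringe-pump addition of 26 (final 3 mM); aq. sodium serinate–NaHCO3 work-up
Reagents that add atoms: CrCl2, Cl[Cr]Cl (chromium and chloride are carried only in 27)
Why: Nozaki–Hiyama–Kishi reaction: zerovalent nickel formed in situ inserts into the C4–OTf bond, the alkenyl group passes to trivalent chromium (27), and the alkenylchromium adds to the C5 aldehyde. The closest known reaction type is the intramolecular Ni/Cr coupling of 2-substituted alkenyl triflates or iodides with aldehydes, used to close medium and large carbocycles that carry an exocyclic methylene next to the new carbinol. The ten-membered carbocycle closes in the 10-exo-trig mode (C4 attacks the C5 carbonyl, oxygen outside the ring). C5 is set by the substrate: the forming bond aligns anti to the C6–O lactone bond (Anh/Cornforth arrangement) while C4, tethered through C7, must approach from the C7 side, which puts the chromium-bound oxygen on the ring periphery and corresponds to Si-face attack, i.e. 5S (5,6-syn). The step needs aldehyde selectivity over lactone, enoates and oxiranes, which the low basicity of alkenylchromium reagents should secure, and cyclisation over oligomerisation, which slow addition at high dilution and the turn elements of the chain (cis-2,3-oxirane, trans-1,10-oxirane, trans-lactone) should secure. β-Elimination toward the C3 oxirane is the side reaction to watch; allylic C–O bonds are normally tolerated next to alkenylchromium centres because the C–Cr bond lies in the alkene plane and is poorly placed for syn elimination to an allene.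

**Compound list**

1 | (S)-5-(hydroxymethyl)furan-2(5H)-one | O=C1O[C@H](CO)C=C1 | starting material
2 | (S)-5-{[(tert-butyldiphenylsilyl)oxy]methyl}furan-2(5H)-one | O=C1O[C@H](CO[Si](c2ccccc2)(c2ccccc2)C(C)(C)C)C=C1 | intermediate
3 | (4R,5S)-5-{[(tert-butyldiphenylsilyl)oxy]methyl}-4-vinyldihydrofuran-2(3H)-one | O=C1O[C@H](CO[Si](c2ccccc2)(c2ccccc2)C(C)(C)C)[C@@H](C=C)C1 | intermediate
4 | secondary ozonide (1,2,4-trioxolane) of 3 | O=C1O[C@H](CO[Si](c2ccccc2)(c2ccccc2)C(C)(C)C)[C@@H](C2OCOO2)C1 | intermediate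
5 | (2S,3S)-2-{[(tert-butyldiphenylsilyl)oxy]methyl}-5-oxotetrahydrofuran-3-carbaldehyde | O=C1O[C@H](CO[Si](c2ccccc2)(c2ccccc2)C(C)(C)C)[C@@H](C=O)C1 | intermediate
6 | (4R,5S)-5-{[(tert-butyldiphenylsilyl)oxy]methyl}-4-[(1S)-1-hydroxybut-3-yn-1-yl]dihydrofuran-2(3H)-one | O=C1O[C@H](CO[Si](c2ccccc2)(c2ccccc2)C(C)(C)C)[C@@H]([C@@H](O)CC#C)C1 | intermediate
7 | triethylsilyl ether of 6 | O=C1O[C@H](CO[Si](c2ccccc2)(c2ccccc2)C(C)(C)C)[C@@H]([C@@H](O[Si](CC)(CC)CC)CC#C)C1 | intermediate
8 | E-alkenyldimethylalane from 7 (methyl on C10, aluminium on C1) | O=C1O[C@H](CO[Si](c2ccccc2)(c2ccccc2)C(C)(C)C)[C@@H]([C@@H](O[Si](CC)(CC)CC)C/C(C)=C/[Al](C)C)C1 | intermediate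
9 | E-alkenyl iodide: lactone with (1S,3E)-4-iodo-3-methyl-1-(triethylsilyloxy)but-3-en-1-yl chain at C7 | O=C1O[C@H](CO[Si](c2ccccc2)(c2ccccc2)C(C)(C)C)[C@@H]([C@@H](O[Si](CC)(CC)CC)C/C(C)=C/I)C1 | intermediate
10 | Mannich base: 9 with a (dimethylamino)methyl group on C11 | CN(C)CC1C(=O)O[C@H](CO[Si](c2ccccc2)(c2ccccc2)C(C)(C)C)[C@H]1[C@@H](O[Si](CC)(CC)CC)C/C(C)=C/I | intermediate
11 | trimethylammonium iodide (methiodide) of 10 | C[N+](C)(C)CC1C(=O)O[C@H](CO[Si](c2ccccc2)(c2ccccc2)C(C)(C)C)[C@H]1[C@@H](O[Si](CC)(CC)CC)C/C(C)=C/I.[I-] | intermediate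
12 | α-methylene lactone (C11=C13) with C8 triethylsilyl ether and E-alkenyl iodide | C=C1C(=O)O[C@H](CO[Si](c2ccccc2)(c2ccccc2)C(C)(C)C)[C@H]1[C@@H](O[Si](CC)(CC)CC)C/C(C)=C/I | intermediate
13 | C8 alcohol: α-methylene lactone with (1S,3E)-1-hydroxy-4-iodo-3-methylbut-3-en-1-yl chain | C=C1C(=O)O[C@H](CO[Si](c2ccccc2)(c2ccccc2)C(C)(C)C)[C@H]1[C@@H](O)C/C(C)=C/I | intermediate
14 | angelic acid, (Z)-2-methylbut-2-enoic acid | C/C=C(/C)C(=O)O | starting material
15 | angelic 2,4,6-trichlorobenzoic anhydride | C/C=C(/C)C(=O)OC(=O)c1c(Cl)cc(Cl)cc1Cl | intermediate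
16 | C8 angelate of 13 (E-alkenyl iodide, C5 silyl ether) | C=C1C(=O)O[C@H](CO[Si](c2ccccc2)(c2ccccc2)C(C)(C)C)[C@H]1[C@@H](OC(=O)/C(C)=C\C)C/C(C)=C/I | intermediate
17 | (R)-but-3-yn-2-ol | C[C@@H](O)C#C | starting material
18 | lithium cyclic (Z)-alkenyl alkoxy alanate from 17 | C[C@H]1O[AlH2-]C=C1.[Li+] | intermediate
19 | (R,Z)-4-(tributylstannyl)but-3-en-2-ol | C[C@@H](O)/C=C\[Sn](CCCC)(CCCC)CCCC | intermediate
20 | (1(10)E,2Z)-dienol: 16 with iodine replaced by the (1Z,3R)-3-hydroxybut-1-en-1-yl group | C=C1C(=O)O[C@H](CO[Si](c2ccccc2)(c2ccccc2)C(C)(C)C)[C@H]1[C@@H](OC(=O)/C(C)=C\C)C/C(C)=C/C=C\[C@@H](C)O | intermediate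
21 | (10R,1R)-trans-1,10-oxirane of 20 (Z-allylic 4R alcohol kept) | C=C1C(=O)O[C@H](CO[Si](c2ccccc2)(c2ccccc2)C(C)(C)C)[C@H]1[C@@H](OC(=O)/C(C)=C\C)C[C@@]1(C)O[C@@H]1/C=C\[C@@H](C)O | intermediate
22 | bis-oxirane carbinol: 21 with cis-(2S,3S)-oxirane, threo to the 4R carbinol | C=C1C(=O)O[C@H](CO[Si](c2ccccc2)(c2ccccc2)C(C)(C)C)[C@H]1[C@@H](OC(=O)/C(C)=C\C)C[C@@]1(C)O[C@@H]1[C@H]1O[C@H]1[C@@H](C)O | intermediate
23 | cis-α,β-epoxy methyl ketone (C4 ketone; oxirane configurations as in 22) | C=C1C(=O)O[C@H](CO[Si](c2ccccc2)(c2ccccc2)C(C)(C)C)[C@H]1[C@@H](OC(=O)/C(C)=C\C)C[C@@]1(C)O[C@@H]1[C@H]1O[C@H]1C(C)=O | intermediate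
24 | C4 enol triflate (1-(trifluoromethylsulfonyloxy)vinyl group on C3; C5 silyl ether) | C=C1C(=O)O[C@H](CO[Si](c2ccccc2)(c2ccccc2)C(C)(C)C)[C@H]1[C@@H](OC(=O)/C(C)=C\C)C[C@@]1(C)O[C@@H]1[C@H]1O[C@H]1C(=C)OS(=O)(=O)C(F)(F)F | intermediate
25 | primary C5 alcohol of 24 | C=C1C(=O)O[C@H](CO)[C@H]1[C@@H](OC(=O)/C(C)=C\C)C[C@@]1(C)O[C@@H]1[C@H]1O[C@H]1C(=C)OS(=O)(=O)C(F)(F)F | intermediate
26 | seco-aldehyde (C5 aldehyde, C4 enol triflate) | C=C1C(=O)O[C@H](C=O)[C@H]1[C@@H](OC(=O)/C(C)=C\C)C[C@@]1(C)O[C@@H]1[C@H]1O[C@H]1C(=C)OS(=O)(=O)C(F)(F)F | intermediate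
27 | C4 alkenylchromium dichloride of 26 | C=C1C(=O)O[C@H](C=O)[C@H]1[C@@H](OC(=O)/C(C)=C\C)C[C@@]1(C)O[C@@H]1[C@H]1O[C@H]1C(=C)[Cr](Cl)Cl | intermediate
28 | (1R,2S,3S,5S,6S,7R,8S,10R)-1,10:2,3-diepoxy-5-hydroxy-8-angeloyloxygermacra-4(15),11(13)-dien-12,6-olide (EANPDB:COMP_00179) | C=C1C(=O)O[C@H]2[C@H]1[C@@H](OC(=O)/C(C)=C\C)C[C@@]1(C)O[C@@H]1[C@H]1O[C@H]1C(=C)[C@@H]2O | target

**Step count and risks**

Total steps: 18. Longest linear sequence: 17 (steps 1–9 and 11–18; step 10 prepares the stannane).

Steps most likely to fail: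

1. Step 18. What may go wrong: addition to the wrong face of the C5 aldehyde, since only the macrocyclic transition state controls it, made worse by loss of the alkenylchromium through β-elimination or protonation during the slow closure. Fallback (sets out from 26, comes back at 28): C5 is no longer set in the C–C bond formation but by reagent-controlled reduction. The closure is run as in step 18 and the carbinol mixture, containing the 5-epimer F1, is oxidised without separation (Dess–Martin periodinane, NaHCO3, CH2Cl2) to the cross-conjugated 4(15)-en-5-one F2. F2 is then reduced at the ketone only with catecholborane and the (S)-methyl-CBS oxazaborolidine at −78 °C, the 1,1-disubstituted alkenyl group acting as the large substituent, which should give 28.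

2. Step 15. What may go wrong: competing deprotonation at C7 (vinylogous to the α-methylene lactone) followed by β-elimination of the C8 or C6 oxygen, or base-induced Z-to-E isomerisation of the angelate. Fallback (sets out from 22, comes back at 24): the α-methylene lactone is masked before any strong base is used. Dimethylamine in THF at 0 °C should add to C13 of 22 to give the amine adduct F3. Parikh–Doering oxidation (SO3·pyridine, DMSO, iPr2NEt) gives the amino ketone F4, and KN(SiMe3)2 with Comins' reagent gives the amino enol triflate F5. Quaternisation with iodomethane to the methiodide F6 (not isolated) and aq. NaHCO3 then restores the methylene group and gives 24.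

3. Step 12. What may go wrong: attack of hydroxide or peroxysulfate on the α-methylene lactone at pH 10, and incomplete discrimination between the two diene double bonds or their faces. Fallback (sets out from 13 and 19, comes back at 21): the 1,10-oxirane is made by hydroxyl direction before the ester is in place. Stannane 19 is silylated (TBSCl, imidazole) to the silyl ether F7, and Stille coupling with 13 (conditions of step 11) gives the diene F8 with a free C8 hydroxyl. A homoallylic-alcohol-directed asymmetric epoxidation (Zr(OtBu)4, chiral bishydroxamic acid ligand of the enantiomer matching the 10R,1R face, cumene hydroperoxide, toluene, 0 °C) gives the 1,10-oxirane F9. Angeloylation as in step 9 gives the ester F10, and HF·pyridine removes the secondary silyl ether to give 21.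

**Further compounds**

F1 | step 18 | 5-epimer of 28 (5R carbinol) | C=C1C(=O)O[C@H]2[C@H]1[C@@H](OC(=O)/C(C)=C\C)C[C@@]1(C)O[C@@H]1[C@H]1O[C@H]1C(=C)[C@H]2O
F2 | step 18 | 5-oxo compound (4(15)-en-5-one) from 28 and F1 | C=C1C(=O)O[C@H]2[C@H]1[C@@H](OC(=O)/C(C)=C\C)C[C@@]1(C)O[C@@H]1[C@H]1O[C@H]1C(=C)C2=O
F3 | step 15 | dimethylamine adduct of 22 (C11 (dimethylamino)methyl lactone, C4 carbinol) | CN(C)CC1C(=O)O[C@H](CO[Si](c2ccccc2)(c2ccccc2)C(C)(C)C)[C@H]1[C@@H](OC(=O)/C(C)=C\C)C[C@@]1(C)O[C@@H]1[C@H]1O[C@H]1[C@@H](C)O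
F4 | step 15 | amino epoxy ketone (C4 ketone of F3) | CN(C)CC1C(=O)O[C@H](CO[Si](c2ccccc2)(c2ccccc2)C(C)(C)C)[C@H]1[C@@H](OC(=O)/C(C)=C\C)C[C@@]1(C)O[C@@H]1[C@H]1O[C@H]1C(C)=O
F5 | step 15 | amino enol triflate from F4 | CN(C)CC1C(=O)O[C@H](CO[Si](c2ccccc2)(c2ccccc2)C(C)(C)C)[C@H]1[C@@H](OC(=O)/C(C)=C\C)C[C@@]1(C)O[C@@H]1[C@H]1O[C@H]1C(=C)OS(=O)(=O)C(F)(F)F
F6 | step 15 | methiodide of F5 | C[N+](C)(C)CC1C(=O)O[C@H](CO[Si](c2ccccc2)(c2ccccc2)C(C)(C)C)[C@H]1[C@@H](OC(=O)/C(C)=C\C)C[C@@]1(C)O[C@@H]1[C@H]1O[C@H]1C(=C)OS(=O)(=O)C(F)(F)F.[I-]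
F7 | step 12 | tert-butyldimethylsilyl ether of 19 | C[C@@H](O[Si](C)(C)C(C)(C)C)/C=C\[Sn](CCCC)(CCCC)CCCC
F8 | step 12 | (1(10)E,2Z)-diene with free C8 hydroxyl and C4 silyl ether | C=C1C(=O)O[C@H](CO[Si](c2ccccc2)(c2ccccc2)C(C)(C)C)[C@H]1[C@@H](O)C/C(C)=C/C=C\[C@@H](C)O[Si](C)(C)C(C)(C)C
F9 | step 12 | (10R,1R)-1,10-oxirane of F8 | C=C1C(=O)O[C@H](CO[Si](c2ccccc2)(c2ccccc2)C(C)(C)C)[C@H]1[C@@H](O)C[C@@]1(C)O[C@@H]1/C=C\[C@@H](C)O[Si](C)(C)C(C)(C)C
F10 | step 12 | C8 angelate of F9 | C=C1C(=O)O[C@H](CO[Si](c2ccccc2)(c2ccccc2)C(C)(C)C)[C@H]1[C@@H](OC(=O)/C(C)=C\C)C[C@@]1(C)O[C@@H]1/C=C\[C@@H](C)O[Si](C)(C)C(C)(C)C
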